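## Retrosynthetic overview
1. The obvious cut, a C6–C2″ aryl–pyranone cross-coupling (6-haloflavone plus a metallated maltol ether), is not used. That bond is bought as the aryl–acetyl bond of the C2v-symmetric phenol 1.
2. The flavone C-ring is formed first. The two free ring positions of 1 are equivalent, so iodination (to 2) and Pd/CO annulation with phenylacetylene 3 can only give the 6-acetylflavone 4.
3. In the key step, run last, the free γ-pyrone is cut [4+2] into C2″–C3″ (silyl enol ether 5 of 4) and O1″–C6″–C5″–C4″ (an α-oxoketene).
4. The ketene branch runs from tert-butyl acetoacetate 6 to diazo ester 7 to methoxy keto ester 8. Heating 8 releases acetyl(methoxy)ketene 9.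
5. Compounds 5 and 9 give cycloadduct 10, which loses silanol to give oppositin 11. The A and B rings are bought, the fused pyranone forms in step 2, and the free pyranone forms in step 6.

Assumption: the SMILES has no stereocentre, and the C6–C2″ axis (ortho groups OMe/OMe against ring O/H) rotates freely. The target is therefore achiral and there is no enantiomer to select.

## Route

**Step 1**
- Reactants: 1, 1-(4-hydroxy-2,6-dimethoxyphenyl)ethan-1-one
- Product: 2, 1-(4-hydroxy-3-iodo-2,6-dimethoxyphenyl)ethan-1-one
- Conditions: NIS (1.0 equiv), TFA (10 mol %), MeCN, 0 °C to rt, dark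
- Reagents that add atoms: N-iodosuccinimide, O=C1CCC(=O)N1I
- Why: This is an electrophilic aromatic iodination ortho to the phenol, where the two open positions are symmetry-equivalent (one regioisomer only) and the first iodine slows a second iodination.

**Step 2**
- Reactants: 2, the iodophenol; 3, phenylacetylene
- Product: 4, 6-acetyl-5,7-dimethoxy-2-phenyl-4H-chromen-4-one
- Conditions: PdCl2(dppf) (5 mol %), CO (10 bar), Et2NH, 100 °C, no Cu
- Reagents that add atoms: phenylacetylene, C#Cc1ccccc1; carbon monoxide, [C-]#[O+]
- Why: This is a carbonylative Sonogashira annulation in which oxidative addition, CO insertion and alkynylation give the o-hydroxyaryl ynone, Et2NH adds to it, and the phenol displaces the amine 6-endo to give the flavone rather than the aurone, while the acetyl and OMe groups are inert and the CO pressure without Cu suppresses benzofuran formation.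

**Step 3**
- Reactants: 4, the 6-acetylflavone
- Product: 5, 6-[1-(tert-butyldimethylsilyloxy)ethenyl]-5,7-dimethoxy-2-phenyl-4H-chromen-4-one
- Conditions: TBSOTf (1.5 equiv), Et3N (3 equiv), CH2Cl2, 0 °C to rt; cold NaHCO3 work-up, Et3N-washed silica
- Reagents that add atoms: TBSOTf, CC(C)(C)[Si](C)(C)OS(=O)(=O)C(F)(F)F
- Why: This is soft enolisation to a silyl enol ether, where the acetyl CH3 is the only enolisable site and any reversible O-silylation of the flavone carbonyl is undone on work-up.

**Step 4**
- Reactants: 6, tert-butyl acetoacetate
- Product: 7, tert-butyl 2-diazo-3-oxobutanoate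
- Conditions: p-ABSA (1.1 equiv), Et3N (1.5 equiv), MeCN, 0 °C to rt
- Reagents that add atoms: 4-acetamidobenzenesulfonyl azide, CC(=O)Nc1ccc(cc1)S(=O)(=O)N=[N+]=[N-]
- Why: This is a Regitz diazo transfer onto an active methylene, and the tert-butyl ester is stable to Et3N.

**Step 5**
- Reactants: 7, the diazo keto ester
- Product: 8, tert-butyl 2-methoxy-3-oxobutanoate (racemic, configurationally labile)
- Conditions: Rh2(OAc)4 (1 mol %), MeOH (10 equiv), CH2Cl2, reflux, slow addition of 7; purify below 60 °C
- Reagents that add atoms: methanol, CO
- Why: This is a Rh(II)-carbenoid O–H insertion into methanol, and the new stereocentre is irrelevant because it becomes sp2 in step 6.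

**Step 6 (key step)**
- Reactants: 5, the flavone silyl enol ether; 8, the methoxy keto ester (3 equiv)
- Product: 11, oppositin, 5,7-dimethoxy-6-(5-methoxy-6-methyl-4-oxo-4H-pyran-2-yl)-2-phenyl-4H-chromen-4-one, formed via 9 and 10 (not isolated)
- Conditions: xylenes, 140 °C, slow addition of 8, N2 sweep to remove t-BuOH; then TFA, CH2Cl2, rt
- Reagents that add atoms: none beyond reactant 8, CC(=O)C(OC)C(=O)OC(C)(C)C, which delivers C5H6O3 as ketene 9, CC(=O)C(OC)=C=O
- Why: Proposed new method: thermal loss of t-BuOH from 8 gives acetyl(methoxy)ketene 9, the unhindered CH2 terminus of 5 attacks the ketene carbon, the acetyl oxygen closes on the silyloxy-stabilised carbon (oxa-[4+2], regiochemistry fixed by polarity) to give 10, and TFA expels TBSOH to aromatise, with any ring-opened 1,3,5-triketone cyclodehydrating to the same single pyranone; the closest known reaction type is the γ-pyrone synthesis that traps acylketenes (from dioxinones, acyl Meldrum's acids or tert-butyl acetoacetates) with vinyl ethers and then eliminates with acid, the untested points are the α-methoxy ketene (harder to generate) and the di-ortho-substituted aryl enol silane, and the neutral-then-acidic conditions spare the base-sensitive flavone.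

## Compound list

| No. | Name | SMILES | Role |
|---|---|---|---|
| 1 | 1-(4-hydroxy-2,6-dimethoxyphenyl)ethan-1-one | CC(=O)c1c(OC)cc(O)cc1OC | starting material |
| 2 | 1-(4-hydroxy-3-iodo-2,6-dimethoxyphenyl)ethan-1-one | CC(=O)c1c(OC)cc(O)c(I)c1OC | intermediate |
| 3 | phenylacetylene | C#Cc1ccccc1 | starting material |
| 4 | 6-acetyl-5,7-dimethoxy-2-phenyl-4H-chromen-4-one | CC(=O)c1c(OC)cc2oc(-c3ccccc3)cc(=O)c2c1OC | intermediate |
| 5 | 6-[1-(TBS-oxy)ethenyl]-5,7-dimethoxy-2-phenyl-4H-chromen-4-one | C=C(O[Si](C)(C)C(C)(C)C)c1c(OC)cc2oc(-c3ccccc3)cc(=O)c2c1OC | intermediate |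
| 6 | tert-butyl acetoacetate | CC(=O)CC(=O)OC(C)(C)C | starting material |
| 7 | tert-butyl 2-diazo-3-oxobutanoate | CC(=O)C(=[N+]=[N-])C(=O)OC(C)(C)C | intermediate |
| 8 | tert-butyl 2-methoxy-3-oxobutanoate (racemic) | CC(=O)C(OC)C(=O)OC(C)(C)C | intermediate |
| 9 | acetyl(methoxy)ketene | CC(=O)C(OC)=C=O | intermediate (transient) |
| 10 | 2-silyloxy-2,3-dihydropyran-4-one cycloadduct (racemic at C2″, centre destroyed on elimination) | CC1=C(OC)C(=O)CC(O1)(O[Si](C)(C)C(C)(C)C)c2c(OC)cc3oc(-c4ccccc4)cc(=O)c3c2OC | intermediate (transient) |
| 11 | oppositin (achiral) | COc1cc2oc(-c3ccccc3)cc(=O)c2c(OC)c1-c1cc(=O)c(OC)c(C)o1 | target |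

## Step count and risks

Total steps: 6. Longest linear sequence: 4 (steps 1, 2, 3, 6).

The three steps most likely to fail, each with one fallback:

1. **Step 6.** The ketene may form slowly or be trapped poorly. Fallback: drop the pericyclic plan and build the ring by enolate chemistry from 4.
   - A LiHMDS/methyl methoxyacetate Claisen condensation gives the 1-aryl-4-methoxybutane-1,3-dione.
   - The LDA dianion is γ-C-acetylated with N-methoxy-N-methylacetamide.
   - TFA cyclodehydrates the resulting 1,3,5-triketone.
2. **Step 2.** The iodide is di-ortho-substituted, and aminocarbonylation or benzofuran formation could compete. Fallback: a route to 4 without Pd or CO, starting from 1.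
   - Ac2O/BF3·OEt2 C-acetylates ortho to the phenol, again at symmetry-equivalent positions.
   - O-benzoylation and Baker–Venkataraman rearrangement follow; only the ortho acetyl enolate can reach the benzoate intramolecularly.
   - AcOH/H2SO4 cyclodehydration gives 4.
3. **Step 3.** The ketone is hindered, the product is hydrolytically labile, and the flavone carbonyl may interfere. Fallback: invert the cycloaddition roles.
   - Convert 4 into its aroylacetate or dioxinone as an aroylketene precursor.
   - Trap the aroylketene with (Z)-1-methoxy-2-(silyloxy)propene made from methoxyacetone.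
   - The flavone then carries an ordinary acylketene, and the OMe sits on the nucleophile.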